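Locants used throughout: C1 is the ketone carbon; C2=C3 is the alkene, with a methyl group on C3; C4–C5–C11–C10 is the cyclobutane (C4 bonded to C3, C11 to C1, a methyl group on C10); C6–C7–C8–C9 is the bridge from C5 to C10; C6 carries a methyl group and C15 (the CH2O carbon). On the cyclobutane, "anti" is the face turned away from the C1–C2–C3 bridge and "syn" the face turned toward it. Compound numbers are those of the steps and of the compound list.

## Analysis of the target

Target 35 is a tricyclic sesquiterpenoid triol carrying three angelate esters, on C7, C9 and C15. Its core is a bicyclo[3.1.1]heptenone of the verbenone type (C1 ketone, C2=C3, cyclobutane C4–C5–C11–C10) whose two one-carbon bridges, C5 and C10, are tied together by the chain C6–C7–C8–C9 into a seven-membered ring. There are seven stereocentres (C4, C5, C6, C7, C9, C10, C11), two of them quaternary (C6, C10). The cage dictates that C6 and C9 stand anti on the cyclobutane while the C5 hydrogen and the C10 methyl stand syn. On the seven-membered ring, C15 and the C9 oxygen are cis, and the C7 oxygen is trans to both. The angelates isomerise to tiglates under base, acid, radical or nucleophilic conditions, the enone is reducible, and any cation next to the four-membered ring invites pinane-type rearrangement. The hard parts are the cyclobutane itself and the substitution of C5, a methylene with no activating neighbour. The strategy rests on one observation: C1–C5 and C11 with the C3 methyl, together with C10, its methyl and C9, are the ten carbons of carvone. Carvone's stereocentre is C11, its β-carbon is C4, and its isopropenyl group supplies C10 and C9.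

## Retrosynthetic reasoning

Ester bonds. The three acyl C–O bonds of 35 are cut last, giving triol enone 32 and angelic acid 33. The angelates would not survive the enolate, hydride, radical and fluoride steps, and one triple esterification ends the route without touching a stereocentre.

C1 carbonyl and C2=C3. The enone of 32 (silyl-protected as 31) is traced to the saturated C2 ketone 28, because C2 is where the carvone carbonyl ends up. The forward transposition oxidises the only α-methylene (C1) to the diosphenol 29 and removes the C2 oxygen through triflate 30. The 1,2-dione can enolise only toward C3, since C11 is a bridgehead, so the regiochemistry is fixed by structure.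

C7–H, C15–H and the two C–O single bonds. Triol 26 (protected as 27) is traced to keto lactone 24, in which C15 and the C9 oxygen are held as one lactone and C7 is a ketone. Hydride then has to do two things: reduce C7 from the open face of the cage, and open the lactone to the C15 and C9 hydroxyls.

C6–C7. Cutting this bond in 24 (through carbinol 23) leads to bromo lactone aldehyde 21. The cut is made here because C6 can be made nucleophilic as a lactone enolate while C7 is an aldehyde. The lactone to the C9 oxygen allows only one configuration at the new quaternary C6. The forward reaction is an intramolecular Reformatsky aldol that closes the seven-membered carbocycle.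

C5–C6 and C5–H. Lactone 17 is traced through tertiary alcohol 15 to bromopropanoate 13 and so to the C5 ketone. Intermolecular additions to a trigonal C5 would meet two similarly hindered faces. The propanoate unit is therefore delivered from the C9 oxygen, which can reach only the anti face, and the C5 oxygen is then replaced by hydrogen while C6 is still tied to C9.

C8–C9. Homoallylic alcohol 12 comes from aldehyde 10 by asymmetric allylation. C9 is set under reagent control, and the allyl group carries C8 and C7.

C5=O. Ketone 9 is traced through oxime 8 and nitrite 6 to alcohol 5. The C9 alkoxy radical sits over C5 and can abstract its anti hydrogen through a six-membered transition state, which turns the unactivated methylene into a carbonyl group.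

C4–C10 (key disconnection). Hydroxy ketone 4 is opened between C4 and C10 to epoxy enone 2. In the forward direction a single-electron donor based on trivalent titanium opens the epoxide to the tertiary C10 radical, which adds 4-exo to the enone β-carbon. One step gives the cyclobutane, the quaternary C10, the C4 stereocentre and the C9 oxygen.

Epoxide. Compound 2 is one epoxidation away from (S)-(+)-carvone 1, which supplies C11 in the required absolute configuration.

## Alternatives that were turned down

Alternative 1: The C4–C5 bond is cut. A cis-fused bicyclo[5.4.0]undecenone A2, with the C5 ketone in the seven-membered ring, would be irradiated. The excited carbonyl abstracts the allylic hydrogen on C4, and the 1,4-biradical closes to the cyclobutanol A1 (Norrish–Yang reaction).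
- For it: the four-membered ring and two stereocentres appear late from an unstrained bicycle, the C4–H bond is weak, and C5 is a carbonyl by construction. On that point it is stronger than the chosen route, which has to oxidise C5 by a remote radical process.
- Against it: the same biradical can cleave the C10–C11 ring-fusion bond (Norrish type 2 fragmentation), and the allylic radical can also bond through C2. A1 still carries a hydroxyl on C5 that must be removed, as in the chosen route. Five stereocentres (C6, C7, C9, C10, C11), two of them quaternary, must first be set in a flexible six–seven system with no rigid template.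
- Comparison: the chosen strategy makes the cyclobutane in step 2 from a chiral-pool terpene and then uses the cage to relay every later stereocentre. The alternative stakes a late, heavily functionalised intermediate on a photoreaction with built-in competing pathways.

Alternative 2: The C7–C8 bond is cut. In A4 the enolate of the methyl ketone on C10 would add to one of two diastereotopic formyl groups on C6, closing the seven-membered ring to the β-hydroxy ketone A3 and leaving the other formyl group as C15.
- For it: one step sets C6 and C7, C6 needs no stereocontrol until then, and the endgame is short. For the C6/C7 region it is more step-economic than the two Reformatsky reactions used here.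
- Against it: it presupposes the bicyclo[3.1.1]heptene with the C5 substituent already on the anti face, which is the real problem and is left unsolved. A quaternary malondialdehyde is prone to deformylation under the basic aldol conditions. Group selectivity rests on small differences, A3 can dehydrate or revert, and the C9 ketone still needs a face-selective reduction next to quaternary C10.
- Comparison: the chosen route answers the same points with a lactone tether, which fixes C6 by geometry and delivers C9 and C15 at the right oxidation level.

Alternative 3: The C9–C10 bond is cut. In A6 a divalent samarium reductant would turn the C9 aldehyde into a ketyl that adds to the methylated β-carbon C10 of a cyclohexenone. Protonation at C11 gives the cis-fused ketone A5.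
- For it: ketyl–enone couplings are a dependable way to build a quaternary carbon beside a carbinol, and the ring fusion comes out cis. The control of C10 is arguably more predictable here than in the titanium step of the chosen route.
- Against it: A5 has no cyclobutane. The C4–C5 bond must still be made later, which leads back to the photochemical closure of Alternative 1 or to another late four-ring closure. The cyclisation is a seven-membered closure in which both alkene carbons end in the new ring, slower than the usual five- and six-membered exo modes. The C3 stereocentre has to be set only to be destroyed.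
- Comparison: it needs two strategic ring closures where the chosen strategy needs one, and it gives up the step economy of starting from a terpene that already contains ten of the fifteen carbons.

Key step: step 2

Assumption: C3 is drawn as the epimer with its methyl on the C5 side, expected after acid equilibration; the other epimer would behave alike, and both converge in step 20. Compound 2 is a mixture at the epoxide carbon and compounds 13 to 21 are mixtures at C6; these centres become trigonal later.

## Route

Step 1
Reactants: 1 (S)-(+)-carvone
Product: 2 (5S)-8,9-epoxycarvone (both epimers at the epoxide carbon)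
Conditions: mCPBA, NaHCO3, CH2Cl2, 0 °C
Reagents that add atoms: mCPBA, O=C(OO)c1cccc(Cl)c1
Why: Prilezhaev epoxidation; the electron-rich 1,1-disubstituted alkene reacts far faster than the electron-poor enone alkene, and the epimer mixture does not matter because C10 becomes a planar radical in step 2.

Step 2
Reactants: 2 (5S)-8,9-epoxycarvone
Product: 4 bicyclic hydroxy ketone (C2 ketone; C9 hydroxymethyl on C10 anti; C10 methyl syn), via titanium enolate 3 (not isolated)
Conditions: Cp2TiCl2 (2.5 equiv), Zn dust, THF, 25 °C, the green Cp2TiCl solution added slowly to 2; then 1 M HCl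
Reagents that add atoms: none
Why: Cp2TiCl, a trivalent titanium single-electron donor made in the flask, binds the epoxide oxygen and cleaves the C10–O bond homolytically, giving the tertiary C10 radical and a tetravalent titanium alkoxide on C9; both epoxide epimers give the same planar radical. The radical adds to the enone β-carbon C4 in a 4-exo-trig closure that forms the C4–C10 bond and the cyclobutane C4–C5–C11–C10 of the bicyclo[3.1.1]heptane. A second Cp2TiCl reduces the resulting α-keto radical to the titanium enolate 3, which takes the reverse ring opening out of play; acid work-up protonates C3. The closest known reaction type is the titanocene-mediated reductive epoxide opening with 4-exo cyclisation onto an α,β-unsaturated carbonyl acceptor. C4 is fixed by geometry, because the one-carbon link from C11 can reach only the face of C4 cis to it. C10 is set in the closure: the CH2O–Ti(Cp)2Cl group, by far the larger of its two substituents, should take the anti position and leave the methyl group over the enolate ring. The step needs ring closure to outrun trapping of the tertiary radical by Cp2TiCl, which would end in β-hydride elimination or reduction. A hindered tertiary radical, an electron-poor acceptor held two atoms away on the ring and a low stationary Cp2TiCl concentration should secure this.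

Step 3
Reactants: 4 bicyclic hydroxy ketone
Product: 5 hydroxy ketal (C2 ethylene ketal)
Conditions: ethylene glycol, PPTS (cat.), benzene, reflux, Dean–Stark
Reagents that add atoms: ethylene glycol, OCCO
Why: Acid-catalysed ketalisation masks C2 so that the C5 ketone made later is the only carbonyl electrophile. C3 equilibrates through the enol to the epimer with its methyl on the C5 side, away from the C10 methyl.

Step 4
Reactants: 5 hydroxy ketal
Product: 6 C9 nitrite ester
Conditions: NOCl, pyridine, −20 °C
Reagents that add atoms: nitrosyl chloride, O=NCl
Why: O-Nitrosation of the primary alcohol; pyridine takes up the HCl, so the ketal is untouched.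

Step 5
Reactants: 6 C9 nitrite ester
Product: 8 C5 oxime with free C9 alcohol, via C5 nitroso alcohol 7 (not isolated)
Conditions: hν (Hg lamp, Pyrex), benzene, N2, 20 °C; then i-PrOH, reflux
Reagents that add atoms: none
Why: Barton nitrite ester photolysis: O–NO homolysis gives the C9 alkoxy radical, which abstracts hydrogen from C5 through a six-membered transition state (O, C9, C10, C4 or C11, C5, H). That is the only δ-hydrogen in reach, because the CH2O arm and that hydrogen both stand on the anti face; NO recombines at C5 and the nitroso compound tautomerises to the oxime on heating. No stereocentre is set, since C5 ends trigonal.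

Step 6
Reactants: 8 C5 oxime
Product: 9 hydroxy cyclobutanone (C5 ketone, C9 alcohol)
Conditions: TiCl3 (aq. HCl), NH4OAc, dioxane–H2O, 25 °C
Reagents that add atoms: water, O
Why: Reductive deoximation: trivalent titanium cleaves the N–O bond and the NH imine hydrolyses, while the buffered medium leaves the dioxolane intact. C5 cannot enolise because both neighbours are bridgeheads.

Step 7
Reactants: 9 hydroxy cyclobutanone
Product: 10 keto aldehyde (C5 ketone, C9 aldehyde)
Conditions: Dess–Martin periodinane, NaHCO3, CH2Cl2, 25 °C
Reagents that add atoms: none
Why: Dess–Martin oxidation of the neopentyl primary alcohol; aldehyde 10 has no α-hydrogen and can neither epimerise nor self-condense.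

Step 8
Reactants: 10 keto aldehyde
Product: 12 (9R)-homoallylic alcohol, via borinate ester 11 (not isolated)
Conditions: (+)-Ipc2B(allyl), Et2O, −78 °C; then HOCH2CH2NH2, 25 °C
Reagents that add atoms: (+)-B-allyldiisopinocampheylborane, C=CCB([C@H]1C[C@H]2C[C@@H]([C@@H]1C)C2(C)C)[C@H]1C[C@H]2C[C@@H]([C@@H]1C)C2(C)C
Why: Brown allylboration through a chair-like six-membered transition state; the reagent derived from (−)-α-pinene attacks the Re face of the aldehyde and sets C9 as R under reagent control, the surroundings of the aldehyde being nearly symmetric. The aldehyde reacts much faster than the hindered cyclobutanone at −78 °C, and the non-oxidative ethanolamine work-up avoids Baeyer–Villiger oxidation of the four-membered ketone.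

Step 9
Reactants: 12 (9R)-homoallylic alcohol
Product: 13 C9 2-bromopropanoate
Conditions: 2-bromopropanoyl bromide, pyridine, DMAP (cat.), CH2Cl2, 0 °C
Reagents that add atoms: 2-bromopropanoyl bromide, CC(Br)C(=O)Br
Why: Acylation of the secondary alcohol by the acid bromide; the bromide-bearing carbon (the future C6) is a mixture, which is irrelevant because it becomes an enolate.

Step 10
Reactants: 13 C9 2-bromopropanoate
Product: 15 hydroxy lactone (C5–C6 bond; C5 tertiary alcohol syn; seven-membered lactone from C15 to the C9 oxygen), via samarium enolate 14 (not isolated)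
Conditions: SmI2 (2.2 equiv), THF, −78 → 0 °C, high dilution; aq. NH4Cl
Reagents that add atoms: none
Why: Samarium Reformatsky reaction: two equivalents of SmI2 reduce the C–Br bond to the trivalent samarium enolate, which adds to the strained C5 ketone and closes the lactone. The enolate hangs from the C9 oxygen on the anti face and can reach only that face of C5, so C6 is bonded anti and the new hydroxyl is syn. The α-bromo ester is reduced far faster than the ketone.

Step 11
Reactants: 15 hydroxy lactone
Product: 16 C5 methyl oxalate
Conditions: MeO2CCOCl, pyridine, DMAP (cat.), CH2Cl2, 0 → 25 °C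
Reagents that add atoms: methyl chlorooxoacetate, COC(=O)C(=O)Cl
Why: Acylation of the tertiary alcohol by the reactive oxalyl half-chloride activates it for radical deoxygenation; elimination is excluded because any alkene at C5 would be a bridgehead alkene.

Step 12
Reactants: 16 C5 methyl oxalate
Product: 17 lactone with C5–H syn
Conditions: Bu3SnH, AIBN, toluene, 110 °C
Reagents that add atoms: none
Why: Radical deoxygenation of a tertiary methyl oxalate (Barton–McCombie type): stannyl radical addition and C–O scission give the C5 cyclobutyl radical, which does not ring-open. C6 is held on the anti face by the lactone bridge to C9, so hydrogen can be delivered only to the syn face, which gives the C5 configuration of the target.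

Step 13
Reactants: 17 lactone
Product: 19 C6 bromo lactone, via lithium enolate 18 (not isolated)
Conditions: LDA, THF, −78 °C; then CBr4, −78 °C
Reagents that add atoms: carbon tetrabromide, BrC(Br)(Br)Br
Why: Enolate halogenation: C6 is the only acidic position, and its lithium enolate is brominated by CBr4; the tertiary bromide forms as an epimer mixture that converges in step 15.

Step 14
Reactants: 19 C6 bromo lactone
Product: 21 bromo lactone aldehyde (C7 aldehyde), via ozonide 20 (not isolated)
Conditions: O3, CH2Cl2, −78 °C; then Me2S, −78 → 25 °C
Reagents that add atoms: ozone, [O-][O+]=O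
Why: Ozonolysis of the terminal alkene with reductive work-up by dimethyl sulfide, which spares the tertiary α-bromo lactone; one carbon leaves as formaldehyde and C7 appears as the aldehyde.

Step 15
Reactants: 21 bromo lactone aldehyde
Product: 23 bridged hydroxy lactone (C6–C7 bond; seven-membered carbocycle closed; C7 carbinol epimeric to the target), via samarium enolate 22 (not isolated)
Conditions: SmI2 (2.2 equiv), THF, −78 °C; aq. NH4Cl
Reagents that add atoms: none
Why: Samarium Reformatsky aldol: SmI2 turns the C6 bromide into the trivalent samarium enolate, which adds to the C7 aldehyde (6-enolendo-exo-trig with respect to the lactone), forming the C6–C7 bond and with it the seven-membered carbocycle. The lactone bridge forces C15 and the C9 oxygen to be cis, so the quaternary C6 is set by C9. The chelated transition state is expected to turn the C7 hydroxyl toward the lactone carbonyl; steps 16 and 17 correct this, and either C7 epimer is usable.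

Step 16
Reactants: 23 bridged hydroxy lactone
Product: 24 bridged keto lactone (C7 ketone)
Conditions: Dess–Martin periodinane, NaHCO3, CH2Cl2, 25 °C
Reagents that add atoms: none
Why: Dess–Martin oxidation under buffered, non-basic conditions; C6 is quaternary and cannot epimerise. Base is avoided because the C9 carboxylate is β to the new ketone.

Step 17
Reactants: 24 bridged keto lactone
Product: 26 triol ketal (C7, C9 and C15 hydroxyls), via hydroxy lactone 25 (not isolated)
Conditions: LiAlH4, THF, −78 °C, then 0 → 25 °C; Rochelle salt work-up
Reagents that add atoms: none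
Why: Hydride reduction in two stages: at −78 °C the C7 ketone is reduced while the cage is intact, from the open face beside the lactone bridge and not from the face shielded by the cyclobutane, which places the C7 hydroxyl trans to C15 as in the target. On warming the lactone is reduced and releases the C15 and C9 hydroxyls.

Step 18
Reactants: 26 triol ketal
Product: 27 tris(tert-butyldimethylsilyl) ether ketal
Conditions: TBSOTf (4.5 equiv), 2,6-lutidine, CH2Cl2, −78 → 0 °C
Reagents that add atoms: tert-butyldimethylsilyl triflate, CC(C)(C)[Si](C)(C)OS(=O)(=O)C(F)(F)F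
Why: Silylation with the silyl triflate, which also reaches the two neopentyl secondary hydroxyls; at low temperature the dioxolane is not activated.

Step 19
Reactants: 27 tris-silyl ether ketal
Product: 28 tris-silyl ether C2 ketone
Conditions: PPTS, acetone–H2O (10:1), 60 °C
Reagents that add atoms: water, O
Why: Mild acid-catalysed ketal hydrolysis; silyl ethers of hindered alcohols survive pyridinium tosylate.

Step 20
Reactants: 28 tris-silyl ether C2 ketone
Product: 29 diosphenol (C1 ketone, C2 enol, C2=C3)
Conditions: SeO2, 1,4-dioxane (trace H2O), 90 °C
Reagents that add atoms: selenium dioxide, O=[Se]=O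
Why: Riley oxidation: SeO2 oxidises the only α-methylene (C1) to the 1,2-dione, which enolises toward C3, the only direction open because C11 is a bridgehead. This moves the carbonyl to C1 and makes C3 trigonal, erasing its configuration.

Step 21
Reactants: 29 diosphenol
Product: 30 diosphenol triflate (C2 triflate)
Conditions: Tf2O, pyridine, CH2Cl2, −78 → 0 °C
Reagents that add atoms: triflic anhydride, O=S(=O)(OS(=O)(=O)C(F)(F)F)C(F)(F)F
Why: O-Sulfonylation of the acidic enol of the diosphenol gives the vinyl triflate at C2.

Step 22
Reactants: 30 diosphenol triflate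
Product: 31 tris-silyl ether enone (C1 ketone, C2=C3)
Conditions: Pd(OAc)2 (5 mol %), PPh3, Bu3N, HCO2H, DMF, 60 °C
Reagents that add atoms: none
Why: Palladium-catalysed formate reduction of a vinyl triflate: oxidative addition to zerovalent palladium, formate exchange, decarboxylation and reductive elimination replace C2–OTf by C2–H. This gives the verbenone-type enone without touching its double bond.

Step 23
Reactants: 31 tris-silyl ether enone
Product: 32 triol enone
Conditions: HF·pyridine, pyridine–THF, 0 → 25 °C
Reagents that add atoms: none
Why: Fluoride cleavage of the three silyl ethers under buffered conditions; the hindered β,β-disubstituted enone is not attacked, and no hydroxyl can reach C1 or C3 across the cage.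

Step 24
Reactants: 32 triol enone; 33 angelic acid
Product: 35 target triangelate CNP0266467.1, via mixed anhydride 34 (not isolated)
Conditions: 33 (6 equiv), 2,4,6-Cl3C6H2COCl, Et3N, toluene, 25 °C; then 32, toluene, 80 °C
Reagents that add atoms: angelic acid, C/C=C(/C)C(=O)O
Why: Yamaguchi esterification: the mixed anhydride acylates all three hydroxyls at the angeloyl carbonyl because the trichlorobenzoyl carbonyl is shielded, and working without a nucleophilic catalyst suppresses Z to E isomerisation to tiglate. No stereocentre is touched.

## Compound list

1 | (S)-(+)-carvone | O=C1C(C)=CC[C@H](C(C)=C)C1 | starting material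
2 | (5S)-8,9-epoxycarvone, both epoxide epimers | O=C1C(C)=CC[C@H](C2(C)CO2)C1 | intermediate
3 | bis(chlorotitanocene) C9 alkoxide C2 enolate | C1[C@H]2CC(O[Ti](Cl)(C3C=CC=C3)C3C=CC=C3)=C(C)[C@@H]1[C@@]2(C)CO[Ti](Cl)(C1C=CC=C1)C1C=CC=C1 | intermediate (not isolated)
4 | bicyclo[3.1.1]heptan-2-one with C3 methyl, C10 methyl syn and C9 hydroxymethyl anti | C1[C@H]2CC(=O)[C@@H](C)[C@@H]1[C@@]2(C)CO | intermediate
5 | C2 ethylene ketal of 4 | C1[C@H]2CC3(OCCO3)[C@@H](C)[C@@H]1[C@@]2(C)CO | intermediate
6 | C9 nitrite ester of 5 | C1[C@H]2CC3(OCCO3)[C@@H](C)[C@@H]1[C@@]2(C)CON=O | intermediate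
7 | C5 nitroso C9 alcohol | O=NC1[C@H]2CC3(OCCO3)[C@@H](C)[C@@H]1[C@@]2(C)CO | intermediate (not isolated)
8 | C5 oxime C9 alcohol | ON=C1[C@H]2CC3(OCCO3)[C@@H](C)[C@@H]1[C@@]2(C)CO | intermediate
9 | C5 cyclobutanone C9 alcohol | O=C1[C@H]2CC3(OCCO3)[C@@H](C)[C@@H]1[C@@]2(C)CO | intermediate
10 | C5 ketone C9 aldehyde | O=C1[C@H]2CC3(OCCO3)[C@@H](C)[C@@H]1[C@@]2(C)C=O | intermediate
11 | diisopinocampheylborinate of 12 | O=C1[C@H]2CC3(OCCO3)[C@@H](C)[C@@H]1[C@@]2(C)[C@H](OB([C@H]1C[C@H]2C[C@@H]([C@@H]1C)C2(C)C)[C@H]1C[C@H]2C[C@@H]([C@@H]1C)C2(C)C)CC=C | intermediate (not isolated)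
12 | (9R)-homoallylic alcohol with C5 ketone | O=C1[C@H]2CC3(OCCO3)[C@@H](C)[C@@H]1[C@@]2(C)[C@H](O)CC=C | intermediate
13 | C9 2-bromopropanoate of 12 | O=C1[C@H]2CC3(OCCO3)[C@@H](C)[C@@H]1[C@@]2(C)[C@H](OC(=O)C(C)Br)CC=C | intermediate
14 | samarium enolate of 13 | O=C1[C@H]2CC3(OCCO3)[C@@H](C)[C@@H]1[C@@]2(C)[C@H](OC(O[Sm](I)I)=CC)CC=C | intermediate (not isolated)
15 | seven-membered lactone (C15 to C9 oxygen) with C5–C6 bond and C5 tertiary alcohol | O=C1C(C)[C@]2(O)[C@H]3CC4(OCCO4)[C@@H](C)[C@@H]2[C@@]3(C)[C@@H](CC=C)O1 | intermediate
16 | C5 methyl oxalate of 15 | O=C1C(C)[C@]2(OC(=O)C(=O)OC)[C@H]3CC4(OCCO4)[C@@H](C)[C@@H]2[C@@]3(C)[C@@H](CC=C)O1 | intermediate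
17 | lactone with C5–H syn, C9 allyl | O=C1C(C)[C@@H]2[C@H]3CC4(OCCO4)[C@@H](C)[C@@H]2[C@@]3(C)[C@@H](CC=C)O1 | intermediate
18 | lithium enolate of 17 | [Li]OC1=C(C)[C@@H]2[C@H]3CC4(OCCO4)[C@@H](C)[C@@H]2[C@@]3(C)[C@@H](CC=C)O1 | intermediate (not isolated)
19 | C6 bromo lactone | O=C1C(C)(Br)[C@@H]2[C@H]3CC4(OCCO4)[C@@H](C)[C@@H]2[C@@]3(C)[C@@H](CC=C)O1 | intermediate
20 | ozonide of 19 | O=C1C(C)(Br)[C@@H]2[C@H]3CC4(OCCO4)[C@@H](C)[C@@H]2[C@@]3(C)[C@@H](CC5OCOO5)O1 | intermediate (not isolated)
21 | C6 bromo lactone with C7 aldehyde | O=C1C(C)(Br)[C@@H]2[C@H]3CC4(OCCO4)[C@@H](C)[C@@H]2[C@@]3(C)[C@@H](CC=O)O1 | intermediate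
22 | samarium enolate of 21 | I[Sm](I)OC1=C(C)[C@@H]2[C@H]3CC4(OCCO4)[C@@H](C)[C@@H]2[C@@]3(C)[C@@H](CC=O)O1 | intermediate (not isolated)
23 | bridged hydroxy lactone, C6–C7 bond formed, C7 carbinol epimeric to target | O=C1[C@]5(C)[C@@H]2[C@H]3CC4(OCCO4)[C@@H](C)[C@@H]2[C@@]3(C)[C@H](O1)C[C@@H]5O | intermediate
24 | bridged keto lactone (C7 ketone) | O=C1[C@]5(C)[C@@H]2[C@H]3CC4(OCCO4)[C@@H](C)[C@@H]2[C@@]3(C)[C@H](O1)CC5=O | intermediate
25 | bridged hydroxy lactone with target C7 configuration | O=C1[C@]5(C)[C@@H]2[C@H]3CC4(OCCO4)[C@@H](C)[C@@H]2[C@@]3(C)[C@H](O1)C[C@H]5O | intermediate (not isolated)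
26 | C7,C9,C15 triol with C2 ketal | OC[C@]1(C)[C@@H]2[C@H]3CC4(OCCO4)[C@@H](C)[C@@H]2[C@@]3(C)[C@H](O)C[C@H]1O | intermediate
27 | tris(tert-butyldimethylsilyl) ether of 26 | CC(C)(C)[Si](C)(C)OC[C@]1(C)[C@@H]2[C@H]3CC4(OCCO4)[C@@H](C)[C@@H]2[C@@]3(C)[C@H](O[Si](C)(C)C(C)(C)C)C[C@H]1O[Si](C)(C)C(C)(C)C | intermediate
28 | tris-silyl ether C2 ketone | CC(C)(C)[Si](C)(C)OC[C@]1(C)[C@@H]2[C@H]3CC(=O)[C@@H](C)[C@@H]2[C@@]3(C)[C@H](O[Si](C)(C)C(C)(C)C)C[C@H]1O[Si](C)(C)C(C)(C)C | intermediate
29 | tris-silyl ether diosphenol (C1 ketone, C2 enol) | CC(C)(C)[Si](C)(C)OC[C@]1(C)[C@@H]2[C@H]3C(=O)C(O)=C(C)[C@@H]2[C@@]3(C)[C@H](O[Si](C)(C)C(C)(C)C)C[C@H]1O[Si](C)(C)C(C)(C)C | intermediate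
30 | tris-silyl ether diosphenol triflate | CC(C)(C)[Si](C)(C)OC[C@]1(C)[C@@H]2[C@H]3C(=O)C(OS(=O)(=O)C(F)(F)F)=C(C)[C@@H]2[C@@]3(C)[C@H](O[Si](C)(C)C(C)(C)C)C[C@H]1O[Si](C)(C)C(C)(C)C | intermediate
31 | tris-silyl ether enone | CC(C)(C)[Si](C)(C)OC[C@]1(C)[C@@H]2[C@H]3C(=O)C=C(C)[C@@H]2[C@@]3(C)[C@H](O[Si](C)(C)C(C)(C)C)C[C@H]1O[Si](C)(C)C(C)(C)C | intermediate
32 | triol enone (C7, C9, C15 hydroxyls) | OC[C@]1(C)[C@@H]2[C@H]3C(=O)C=C(C)[C@@H]2[C@@]3(C)[C@H](O)C[C@H]1O | intermediate
33 | angelic acid, (Z)-2-methylbut-2-enoic acid | C/C=C(/C)C(=O)O | starting material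
34 | angelic 2,4,6-trichlorobenzoic anhydride | C/C=C(/C)C(=O)OC(=O)c1c(Cl)cc(Cl)cc1Cl | intermediate (not isolated)
35 | target, C7,C9,C15-tri-O-angeloyl triol enone (CNP0266467.1) | C/C=C(/C)C(=O)OC[C@]1(C)[C@@H]2[C@H]3C(=O)C=C(C)[C@@H]2[C@@]3(C)[C@H](OC(=O)/C(C)=C\C)C[C@H]1OC(=O)/C(C)=C\C | target

## Step count and least certain steps

Total step count: 24. Longest linear sequence: 24 steps, from 1; angelic acid 33 enters in the last step.

Step 2 (key step). The tertiary radical may be captured by a second Cp2TiCl before the strained 4-exo closure, ending in β-hydride elimination or simple reduction. The closure may also show poor facial selectivity at C10, putting the CH2O arm syn. Fallback, from 1 and back at 4: allylic hydroxylation of the isopropenyl methyl of 1 (SeO2, t-BuOOH) would give 10-hydroxycarvone F1. Hydrogen-atom transfer from an iron hydride (Fe(acac)3, PhSiH3, EtOH) to its 1,1-disubstituted alkene would generate the same C10 radical without any radical-trapping metal in stoichiometric amount. After 4-exo addition and reduction of the α-keto radical this leads directly to 4.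

Step 5. β-Scission of the C9–C10 bond (loss of formaldehyde) may compete with abstraction of the strong cyclobutane C–H bond, and the nitroso dimer may resist tautomerisation. Fallback, from 1 and back at 10, carrying the C5 oxygen from the start. Carvone 1 would be converted to its extended dienol silyl ether F2 (TBSOTf, Et3N). Peracid γ-oxidation would give the γ-hydroxy enone F3, hydroxylated at the future C5, and a second epoxidation the hydroxy epoxide F4. The titanium cyclisation of step 2 would then give the diol ketone F5, ketalisation the diol ketal F6, and double Dess–Martin oxidation the keto aldehyde 10. The C5 configuration is irrelevant, since it ends as a ketone.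

Step 10. The samarium enolate may be protonated or react between molecules before it finds the hindered C5 carbonyl. Fallback, from 12 and back at 17, by olefination and reduction instead of the tether. Silylation of 12 would give the silyl ether F7. Horner–Wadsworth–Emmons reaction of the cyclobutanone with methyl 2-(dimethoxyphosphoryl)propanoate would give the alkylidene ester F8, and Mg in MeOH the saturated ester F9 as a mixture at C5. Fluoride would free the hydroxy esters F10. On acid catalysis only the C5 epimer with the side chain anti can close to lactone 17, and the other epimer is separated. This fallback is shorter but gives up control of C5, which is why it is not the main route.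

Step 15. The doubly bridged aldolate is strained and may revert, or the enolate may act as a base and expel the C9 carboxylate from the β-acyloxy aldehyde. Fallback, from 17 and back at 23 or its C7 epimer 25, both of which step 16 oxidises to 24. Methanolysis of 17 (NaOMe, MeOH) would give the hydroxy ester F11, and silylation the silyl ether F12. Enolate bromination would give the bromo ester F13 and ozonolysis the aldehyde F14. The SmI2 aldol without the lactone bridge would then close the seven-membered ring to the β-hydroxy ester F15. After fluoride, the C6 epimer whose ester is cis to the C9 oxygen lactonises to 23 or 25. C6 control is lost in the ring closure and regained only by this selective lactonisation.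

Step 20. Selenium dioxide may over-oxidise, hydroxylate C3 through the more substituted enol, or strip silyl ethers through its acidity. Fallback, from 28 and back at 31. Thermodynamic enol triflation (Tf2O, 2,6-di-tert-butyl-4-methylpyridine) would give the C2=C3 enol triflate F16, and palladium–formate reduction the α-pinene-type alkene F17. Allylic oxidation at C1 with t-BuOOH and Rh2(cap)4 (dirhodium tetracaprolactamate), the α-pinene to verbenone transformation, would give 31. A minor C1=C2 regioisomer would funnel through the same allyl radical.

Step 24. Acylation of the two neopentyl secondary hydroxyls may stall, and prolonged heating may isomerise angelate to tiglate. Fallback, from 32 and back at 35, building the Z alkenes on the molecule. Esterification of 32 with 2-[bis(2,2,2-trifluoroethoxy)phosphoryl]propanoic acid (DCC, DMAP) would give the tris(phosphonopropanoate) F18. Threefold Still–Gennari olefination with acetaldehyde (KHMDS, 18-crown-6, THF, −78 °C) would give the three (Z)-2-methylbut-2-enoates of 35.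

## Further compounds

F1 | step 2 | 10-hydroxycarvone | O=C1C(C)=CC[C@H](C(=C)CO)C1
F2 | step 5 | extended dienol tert-butyldimethylsilyl ether of carvone | CC(C)(C)[Si](C)(C)OC1=C(C)C=C[C@H](C(C)=C)C1
F3 | step 5 | γ-hydroxy carvone (hydroxyl on the future C5) | O=C1C(C)=CC(O)[C@H](C(C)=C)C1
F4 | step 5 | γ-hydroxy 8,9-epoxycarvone | O=C1C(C)=CC(O)[C@H](C2(C)CO2)C1
F5 | step 5 | bicyclic C5,C9 diol C2 ketone | OC1[C@H]2CC(=O)[C@@H](C)[C@@H]1[C@@]2(C)CO
F6 | step 5 | bicyclic C5,C9 diol C2 ketal | OC1[C@H]2CC3(OCCO3)[C@@H](C)[C@@H]1[C@@]2(C)CO
F7 | step 10 | C9 tert-butyldimethylsilyl ether of 12 | O=C1[C@H]2CC3(OCCO3)[C@@H](C)[C@@H]1[C@@]2(C)[C@H](O[Si](C)(C)C(C)(C)C)CC=C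
F8 | step 10 | C5=C6 alkylidene methyl ester | COC(=O)C(C)=C1[C@H]2CC3(OCCO3)[C@@H](C)[C@@H]1[C@@]2(C)[C@H](O[Si](C)(C)C(C)(C)C)CC=C
F9 | step 10 | saturated methyl ester, mixture at C5 and C6 | COC(=O)C(C)C1[C@H]2CC3(OCCO3)[C@@H](C)[C@@H]1[C@@]2(C)[C@H](O[Si](C)(C)C(C)(C)C)CC=C
F10 | step 10 | C9 hydroxy methyl esters, mixture at C5 and C6 | COC(=O)C(C)C1[C@H]2CC3(OCCO3)[C@@H](C)[C@@H]1[C@@]2(C)[C@H](O)CC=C
F11 | step 15 | C9 hydroxy methyl ester with C5 side chain anti | COC(=O)C(C)[C@@H]1[C@H]2CC3(OCCO3)[C@@H](C)[C@@H]1[C@@]2(C)[C@H](O)CC=C
F12 | step 15 | C9 silyl ether of F11 | COC(=O)C(C)[C@@H]1[C@H]2CC3(OCCO3)[C@@H](C)[C@@H]1[C@@]2(C)[C@H](O[Si](C)(C)C(C)(C)C)CC=C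
F13 | step 15 | C6 bromo methyl ester | COC(=O)C(C)(Br)[C@@H]1[C@H]2CC3(OCCO3)[C@@H](C)[C@@H]1[C@@]2(C)[C@H](O[Si](C)(C)C(C)(C)C)CC=C
F14 | step 15 | C6 bromo methyl ester with C7 aldehyde | COC(=O)C(C)(Br)[C@@H]1[C@H]2CC3(OCCO3)[C@@H](C)[C@@H]1[C@@]2(C)[C@H](O[Si](C)(C)C(C)(C)C)CC=O
F15 | step 15 | tricyclic β-hydroxy methyl ester, mixture at C6 and C7 | COC(=O)C1(C)[C@@H]2[C@H]3CC4(OCCO4)[C@@H](C)[C@@H]2[C@@]3(C)[C@H](O[Si](C)(C)C(C)(C)C)CC1O
F16 | step 20 | tris-silyl ether C2=C3 enol triflate | CC(C)(C)[Si](C)(C)OC[C@]1(C)[C@@H]2[C@H]3CC(OS(=O)(=O)C(F)(F)F)=C(C)[C@@H]2[C@@]3(C)[C@H](O[Si](C)(C)C(C)(C)C)C[C@H]1O[Si](C)(C)C(C)(C)C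
F17 | step 20 | tris-silyl ether C2=C3 alkene | CC(C)(C)[Si](C)(C)OC[C@]1(C)[C@@H]2[C@H]3CC=C(C)[C@@H]2[C@@]3(C)[C@H](O[Si](C)(C)C(C)(C)C)C[C@H]1O[Si](C)(C)C(C)(C)C
F18 | step 24 | tris[2-(bis(2,2,2-trifluoroethoxy)phosphoryl)propanoate] of 32 | CC(C(=O)OC[C@]1(C)[C@@H]2[C@H]3C(=O)C=C(C)[C@@H]2[C@@]3(C)[C@H](OC(=O)C(C)P(=O)(OCC(F)(F)F)OCC(F)(F)F)C[C@H]1OC(=O)C(C)P(=O)(OCC(F)(F)F)OCC(F)(F)F)P(=O)(OCC(F)(F)F)OCC(F)(F)F
A1 | alternative 1 | tetrakis-silyl tricyclic C5 cyclobutanol | CC(C)(C)[Si](C)(C)OC[C@]1(C)[C@]2(O)[C@H]3[C@@H](O[Si](C)(C)C(C)(C)C)C=C(C)[C@@H]2[C@@]3(C)[C@H](O[Si](C)(C)C(C)(C)C)C[C@H]1O[Si](C)(C)C(C)(C)C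
A2 | alternative 1 | cis-fused bicyclo[5.4.0]undecenone with C5 ketone | CC(C)(C)[Si](C)(C)OC[C@]1(C)C(=O)[C@H]2[C@@H](O[Si](C)(C)C(C)(C)C)C=C(C)C[C@@]2(C)[C@H](O[Si](C)(C)C(C)(C)C)C[C@H]1O[Si](C)(C)C(C)(C)C
A3 | alternative 2 | tricyclic β-hydroxy ketone with C15 aldehyde | O=C[C@]1(C)[C@@H]2[C@H]3CC=C(C)[C@@H]2[C@@]3(C)C(=O)C[C@H]1O
A4 | alternative 2 | C6 dialdehyde with C10 methyl ketone | O=CC(C)(C=O)[C@@H]1[C@H]2CC=C(C)[C@@H]1[C@@]2(C)C(C)=O
A5 | alternative 3 | cis-fused bicyclic ketone with C9 alcohol and quaternary C10 | CC(C)(C)[Si](C)(C)OC[C@]1(C)C3(OCCO3)[C@H]2C(=O)C[C@@H](C)C[C@@]2(C)[C@H](O)C[C@H]1O[Si](C)(C)C(C)(C)C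
A6 | alternative 3 | cyclohexenone with C9 aldehyde side chain | CC(C)(C)[Si](C)(C)OC[C@@](C)([C@@H](CC=O)O[Si](C)(C)C(C)(C)C)C1(OCCO1)C1=C(C)C[C@H](C)CC1=O
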